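**Conventions.** Daucane numbering is used throughout. Ring A is the cyclopentane C1–C2–C3–C4–C5 (C1 = quaternary carbon with the angular methyl, C4 = carbon with oxygen and isopropyl, C5 = ring-fusion CH). Ring B is the seven-membered ring C1, C5, C6, C7, C8, C9, C10 (C6 = carbinol, C8/C9 = epoxide). β is the face of the C1 methyl group, α the opposite face. Compounds are numbered 1–27 in the order of the steps.

**Remarks on the chemistry (assumptions).**
1. The 4-hydroxy-3-methoxybenzoate sits on the tertiary C4 oxygen and the C6 hydroxyl is free; the route is built for exactly this regioisomer.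
2. The (S,S) ligand of step 2 and the (R) catalyst of step 8 are assigned from the usual facial models. The configuration of 6 and of 14 is checked when first made, and the antipodal ligand or catalyst is taken if it is the opposite.

## Analysis of the target

The target is a daucane sesquiterpenoid: a trans-fused hydroazulene made of cyclopentane ring A and cycloheptane ring B, with an isopropyl group and an aryl ester on C4, an angular methyl on C1, a secondary alcohol on C6 and a trisubstituted 8,9-epoxide. It has six stereocentres, (1R,4R,5S,6S,8R,9S). On ring A the C1 methyl, the C4 oxygen and the C5–C6 bond all lie on the β face (H5 is α, hence the trans fusion); the C6 hydroxyl and the epoxide oxygen both lie on the α face. C1 is an all-carbon quaternary centre and C4 a fully substituted carbinol carbon, and both flank the ring-fusion carbon C5, so three contiguous crowded centres must be set with relative and absolute control. The sensitive elements are the acid-labile epoxide, the free phenol, and above all the hindered tertiary ester placed 1,3 to a free secondary hydroxyl. Acyl transfer from O4 to O6 is downhill, so base must be avoided once both groups are present, and direct esterification of the 4,6-diol would acylate O6 first. The β-hydroxy carbonyl intermediates (C4–OH with a C6 carbonyl) can also open ring A by retro-aldol cleavage or dehydrate. The plan rests on the cis 1,2-relationship on ring A between the C4 oxygen and the carbon C6 on C5: O4–C4–C5–C6 is the four-atom unit of a β-lactone fused across C4–C5, a temporary ring that fixes C4 and C5 together.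

## Retrosynthetic reasoning

**27 ⇐ 26 ⇐ 25.** The last operations are removal of the phenol benzyl group and formation of the two epoxide C–O bonds. The phenol stays benzylated to the end because hydrogenolysis is neutral, which excludes O4→O6 acyl migration, and is possible once no alkene remains. The epoxide is made late from alkene 25 because it is the most acid-sensitive group and because the free α-hydroxyl on C6 can steer the oxidant to the α face of C8=C9, the face the angular methyl also leaves open.

**25 ⇐ 24 ⇐ 21 + 23.** The ester C(=O)–O4 bond is cut to the tertiary alcohol and aroyl chloride 23 (from acid 22). O6 must be masked during this acylation, since the secondary hydroxyl would otherwise react first. A silyl ether (21, from diol 20) is removable under buffered, non-basic conditions. The protect/acylate/unmask sequence is the price of the unusual ester position; a one-step esterification of 20 would give the wrong regioisomer.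

**20 ⇐ 19.** The C6–H bond is cut. With ring B closed, the C6 carbonyl of 19 has O4 on its β face, so a hydride delivered from a reagent bound to O4 sets the 6α-alcohol. An external hydride would probably approach from the other face.

**19 ⇐ 18.** The C8=C9 bond is cut by ring-closing metathesis to a diene carrying an allyl group on C1 and a methallyl ketone on C5. These arms are trans on ring A, which is exactly what the trans-fused seven-membered ring needs.

**18 ⇐ 15 + 16; 15 ⇐ 14.** The C6–C7 bond is cut to Weinreb amide 15 and methallyl Grignard reagent 16. The amide comes from β-lactone 14 by acyl C–O cleavage. This frees the C4 hydroxyl for the directed reduction and turns the lactone carbonyl into an acyl group that accepts one carbon nucleophile only.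

**14 ⇐ 12 (key disconnection).** The C4–C5 bond and the O4–C6 bond are cut together, giving the open-chain keto acid 12. Forward, an enolate at C5 generated on a chiral catalyst adds to the C4 isopropyl ketone and the aldolate is trapped as the lactone. Ring A, the C4 carbinol with its isopropyl group, and C5 are made in one step; the cis O4/C6 relationship is enforced by the four-membered ring. The single stereocentre of 12 is the quaternary C1.

**12 ⇐ 11 ⇐ 10 ⇐ 8 + 9; 8 ⇐ 7 ⇐ 6.** The isopropyl ketone comes from addition of 9 to aldehyde 8 and oxidation. The 1,6-relationship of the ester and aldehyde carbons in 8 is that of a cleaved cyclohexanone: the C1–C2 bond of α-hydroxy ketone 7 is cut oxidatively, and 7 comes from hydroxylation of ketone 6 on the side remote from the quaternary carbon.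

**6 ⇐ 4 + 5; 4 ⇐ 1 + 2.** The C1–CH3 bond is cut by catalytic asymmetric conjugate addition of the methyl group of 5 to enone 4, which sets the only stereocentre that is not made under the influence of another. Enone 4 comes from 1 and 2 by addition and carbonyl transposition.

## Alternatives that were turned down

**Alternative 1:** The disconnection removes C7 and C8 from ring B, so that ring B is the two-carbon ring expansion of a cis-fused bicyclo[3.3.0]octanone A1 (ring A plus a cyclopentanone, O4 as a triethylsilyl ether). In the forward step the enamine of A1 (C6=C9) undergoes [2+2] cycloaddition with an alkynoate ester and the aminocyclobutene opens electrocyclically to the cycloheptadiene A2, which has the C8 methyl and the C8=C9 double bond in place.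
- For: a thermal ring expansion that fixes the position of the trisubstituted alkene without metathesis on a 1,1-disubstituted alkene; enamine formation away from C5 is reliable.
- Against: A2 carries an ester carbon on C7 that the target lacks and that must be hydrolysed and decarboxylated. The cis ring fusion of A1 is carried into A2, so C5 must later be epimerised through the C6 ketone. A1 already contains C1, C4 and C5, so the crowded ring A triad is only moved into a substrate needing its own stereocontrolled synthesis.
- Comparison: for building ring B this route is at least as strong as the chosen one, which depends on metathesis of a sensitive β,γ-unsaturated ketone. The chosen route offers instead direct, catalyst-controlled formation of C4 and C5 in the trans-fused series, no carbon to excise, and a shorter sequence overall.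

**Alternative 2:** The disconnection is the C1–C5 bond of ring A, traced to a 1,2-shift: ring A is the ring-expanded form of cyclobutanol A3, whose carbinol carbon (the later C4) bears a trans-epoxide (C5–C6). In the forward step a Lewis acid opens the epoxide at C5 while the quaternary ring carbon C1 migrates from C4 to C5 with inversion at C5 (semipinacol rearrangement), giving cyclopentanone A4 with the C6 hydroxyl.
- For: the step is stereospecific, so C5 and C6 are read off from the epoxide and the C6 carbinol arrives correct without a reduction; strain release drives it; both arms for ring B are already present.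
- Against: A4 has a carbonyl at C4, so the isopropyl group and tertiary oxygen must still be installed by adding a branched organometallic to a hindered, enolisable β-hydroxy cyclopentanone, from one face, against enolisation, reduction and retro-aldol cleavage. The rearrangement must also prefer migration of C1 over the C3 methylene, and A3 needs a quaternary stereocentre on a cyclobutane plus a selective epoxidation.
- Comparison: on C6 this alternative is stronger. The chosen strategy offers in exchange an isopropyl group that is on the future C4 from the start (the ketone carbon of 12), with the C4 carbinol formed in the same step that sets C5.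

**Alternative 3:** The disconnection is C8=C9 by ring-closing metathesis of a diene with ring A complete, ring A itself being traced to (S)-terpinen-4-ol A5, whose carbinol carbon and isopropyl group map onto C4. In the forward step the ruthenium metathesis catalyst joins the C1 allyl group to the C6 methallyl carbinol and gives A6, which is diol 20.
- For: it is the shortest plan; C4 is bought with its oxygen and isopropyl group; the metathesis runs on a diol, not a β,γ-unsaturated ketone, so double-bond migration is no concern.
- Against: A5 is usually supplied with modest enantiomeric purity, and C4 would be the only control element. The quaternary C1 would have to be created at a fully substituted β-carbon under 1,3-induction of uncertain sense from a carbon bearing both oxygen and isopropyl, and C5 and C6 would follow by substrate control, so an error at C1 propagates.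
- Comparison: this alternative is stronger in step count and equal in the endgame (the ester problem is the same). The chosen strategy offers catalyst control of the absolute configuration at C1 and of the C4/C5 pair, independent of substrate bias, and an upgrade of enantiomeric purity in its key step.

Key step: step 8

## Route

**Step 1**
Reactants: 1 3-ethoxycyclohex-2-en-1-one; 2 allylmagnesium bromide
Product: 4 3-allylcyclohex-2-en-1-one, via 1-allyl-3-ethoxycyclohex-2-en-1-ol 3 (not isolated)
Conditions: allylMgBr (1.2 equiv), THF, 0 °C; then 1 M aq. HCl, 0 °C, 20 min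
Reagents that add atoms: allylmagnesium bromide (2), C=CC[Mg]Br; water, O
Why: 1,2-addition of the Grignard reagent to the vinylogous ester gives carbinol 3, which on acid hydrolysis of the enol ether and loss of water transposes the carbonyl (Stork–Danheiser sequence); short, cold acid treatment keeps the skipped diene from moving into conjugation.

**Step 2**
Reactants: 4 3-allylcyclohex-2-en-1-one; 5 trimethylaluminium
Product: 6 (R)-3-allyl-3-methylcyclohexan-1-one
Conditions: Me3Al (2 equiv), Cu(OTf)2 (5 mol%), (S,S)-phosphoramidite ligand [O,O'-(biphenyl-2,2'-diyl) N,N-bis((S)-1-(naphthalen-2-yl)ethyl)phosphoramidite] (10 mol%), Et2O, −30 °C; then aq. HCl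
Reagents that add atoms: trimethylaluminium (5), C[Al](C)C
Why: Copper/phosphoramidite-catalysed asymmetric conjugate addition of a methyl group from Me3Al to the β,β-disubstituted enone builds the C1 quaternary centre, the ligand deciding which enone face receives methyl; the Lewis-acidic, weakly basic aluminium reagent should spare the doubly allylic CH2.

**Step 3**
Reactants: 6 (R)-3-allyl-3-methylcyclohexan-1-one
Product: 7 (5R)-5-allyl-2-hydroxy-5-methylcyclohexan-1-one (both C2 epimers)
Conditions: KN(SiMe3)2 (1.1 equiv), THF, −78 °C; 3-phenyl-2-(phenylsulfonyl)oxaziridine (1.3 equiv), −78 °C; aq. NH4Cl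
Reagents that add atoms: 3-phenyl-2-(phenylsulfonyl)oxaziridine, O=S(=O)(c1ccccc1)N1OC1c1ccccc1
Why: Kinetic deprotonation takes the α-methylene remote from the quaternary carbon (the other one is neopentyl and shielded) and the enolate is hydroxylated by the N-sulfonyloxaziridine (Davis oxidation), which leaves the terminal alkene alone; the new carbinol centre is destroyed in step 4, so its configuration does not matter.

**Step 4**
Reactants: 7 (5R)-5-allyl-2-hydroxy-5-methylcyclohexan-1-one
Product: 8 methyl (3R)-3-allyl-3-methyl-6-oxohexanoate
Conditions: Pb(OAc)4 (1.1 equiv), MeOH/toluene 1:1, 0 °C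
Reagents that add atoms: methanol, CO
Why: Lead tetraacetate cleaves the α-ketol through its methanol hemiketal (Criegee-type cleavage), so the carbonyl carbon leaves as the methyl ester on the CH2 next to the quaternary centre and the carbinol carbon as the aldehyde; the monosubstituted alkene is inert at 0 °C.

**Step 5**
Reactants: 8 methyl (3R)-3-allyl-3-methyl-6-oxohexanoate; 9 isopropylmagnesium chloride
Product: 10 methyl (3R)-3-allyl-6-hydroxy-3,7-dimethyloctanoate (both C6 epimers)
Conditions: iPrMgCl (1.2 equiv), THF, −78 °C; aq. NH4Cl
Reagents that add atoms: isopropylmagnesium chloride (9), CC(C)[Mg]Cl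
Why: Grignard addition to the unhindered aldehyde is much faster at −78 °C than attack on the methyl ester, which sits on a neopentyl CH2; the carbinol configuration is irrelevant because it is oxidised next.

**Step 6**
Reactants: 10 methyl (3R)-3-allyl-6-hydroxy-3,7-dimethyloctanoate
Product: 11 methyl (3R)-3-allyl-3,7-dimethyl-6-oxooctanoate
Conditions: Dess–Martin periodinane, NaHCO3, CH2Cl2, 0 °C to rt
Reagents that add atoms: none
Why: Dess–Martin oxidation of the secondary alcohol under buffered, neutral conditions; the only stereocentre is quaternary and cannot epimerise.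

**Step 7**
Reactants: 11 methyl (3R)-3-allyl-3,7-dimethyl-6-oxooctanoate
Product: 12 (3R)-3-allyl-3,7-dimethyl-6-oxooctanoic acid
Conditions: LiOH (3 equiv), THF/MeOH/H2O, 40 °C; then 1 M HCl to pH 3
Reagents that add atoms: lithium hydroxide, [Li+].[OH-]
Why: Saponification of the methyl ester; the isopropyl ketone and the quaternary centre are untouched by aqueous hydroxide at this temperature.

**Step 8**
Reactants: 12 (3R)-3-allyl-3,7-dimethyl-6-oxooctanoic acid
Product: 14 (1R,2R,5R)-2-allyl-5-isopropyl-2-methyl-6-oxabicyclo[3.2.0]heptan-7-one, via mixed carboxylic sulfonic anhydride 13 (not isolated)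
Conditions: TsCl (1.3 equiv, slow addition), (R)-2-phenyl-3,4-dihydro-2H-benzo[4,5]thiazolo[3,2-a]pyrimidine (20 mol%), LiCl (1 equiv), iPr2NEt (4 equiv), CH2Cl2, rt
Reagents that add atoms: none
Why: The carboxylate of 12 is sulfonylated to mixed anhydride 13, which acylates the amidine nitrogen of the isothiourea, and iPr2NEt then removes a C5 proton to give the (Z)-ammonium enolate, held planar by the S···O contact. Its addition to the C4 isopropyl ketone, activated by Li+, forms the C4–C5 bond and closes ring A in a 5-exo-trig (enolexo) aldol step; the tertiary aldolate then attacks the acyl ammonium carbon in a 4-exo-trig closure that forms the O4–C6 lactone bond and frees the catalyst. The closest known reaction type is the nucleophile-catalysed aldol-lactonisation of keto acids to cyclopentane-fused β-lactones with cinchona or isothiourea catalysts. C5 is controlled by the catalyst: the pseudoaxial phenyl group next to the acylated nitrogen covers one enolate face and the ketone is taken up on the other, which for the (R) catalyst is predicted to place C6 cis to the C1 methyl. C4 is controlled by the ring: only the aldolate whose oxygen is cis to C6 can close the four-membered lactone, and lactonisation withdraws it from the retro-aldol equilibrium. The selectivity needed is diastereoselection relative to C1, for which the substrate offers almost no bias (methyl against allyl on the quaternary carbon), so catalyst control should prevail and any minor enantiomer of 12 is diverted into a separable diastereomer. Chemoselectivity rests on the fact that only the activated acyl group is acidic enough for the amine base, while the quaternary C1 (Thorpe–Ingold effect) and slow addition of TsCl favour cyclisation over intermolecular acylation.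

**Step 9**
Reactants: 14 (1R,2R,5R)-2-allyl-5-isopropyl-2-methyl-6-oxabicyclo[3.2.0]heptan-7-one
Product: 15 (1R,2R,5R)-5-allyl-2-hydroxy-2-isopropyl-N-methoxy-N,5-dimethylcyclopentane-1-carboxamide
Conditions: MeNH(OMe)·HCl (4 equiv), Me3Al (4 equiv), CH2Cl2, 0 °C to rt; cold 0.5 M HCl
Reagents that add atoms: N,O-dimethylhydroxylamine hydrochloride, CNOC.Cl
Why: The aluminium amide formed in the flask attacks the strained acyl carbon and cleaves the acyl C–O bond (Weinreb aminolysis of a β-lactone), releasing the C4 hydroxyl; C5 keeps its configuration, which has the amide cis to the smaller groups (methyl, hydroxyl) and is also the less crowded one.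

**Step 10**
Reactants: 15 (1R,2R,5R)-5-allyl-2-hydroxy-2-isopropyl-N-methoxy-N,5-dimethylcyclopentane-1-carboxamide; 16 2-methylallylmagnesium chloride
Product: 18 1-[(1R,2R,5R)-5-allyl-2-hydroxy-2-isopropyl-5-methylcyclopentyl]-3-methylbut-3-en-1-one, via chelated N-methoxy-N-methyl hemiaminal 17 (not isolated)
Conditions: 2-methylallylMgCl (3 equiv), THF, −78 to −20 °C; quench at −78 °C into aq. NH4Cl
Reagents that add atoms: 2-methylallylmagnesium chloride (16), CC(=C)C[Mg]Cl
Why: The first equivalent deprotonates the C4 hydroxyl and the next adds to the amide to give the chelated tetrahedral adduct 17, which survives until the quench and so allows only one addition (Weinreb ketone synthesis); the allylic Grignard reagent reacts through a compact six-membered transition state and tolerates the hindered carbonyl, and the cold neutral quench limits double-bond migration and retro-aldol cleavage.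

**Step 11**
Reactants: 18 1-[(1R,2R,5R)-5-allyl-2-hydroxy-2-isopropyl-5-methylcyclopentyl]-3-methylbut-3-en-1-one
Product: 19 4β-hydroxydauc-8-en-6-one, (3R,3aR,8aR)-3-hydroxy-3-isopropyl-6,8a-dimethyl-1,2,3,3a,8,8a-hexahydroazulen-4(5H)-one
Conditions: second-generation Grubbs catalyst (5 mol%), 2,6-dichloro-1,4-benzoquinone (10 mol%), CH2Cl2 (0.005 M), 40 °C
Reagents that add atoms: none
Why: Ring-closing metathesis: the catalyst loads on the monosubstituted allyl terminus and closes onto the 1,1-disubstituted alkene, giving the seven-membered ring with the trisubstituted C8=C9 bond; the two arms are trans on ring A, as the trans-fused hydroazulene needs, and the quinone suppresses ruthenium hydride isomerisation of the β,γ-unsaturated ketone.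

**Step 12**
Reactants: 19 4β-hydroxydauc-8-en-6-one
Product: 20 dauc-8-ene-4β,6α-diol (jaeschkeanadiol), (3R,3aS,4S,8aR)-3-isopropyl-6,8a-dimethyl-1,2,3,3a,4,5,8,8a-octahydroazulene-3,4-diol
Conditions: Me4NBH(OAc)3 (5 equiv), MeCN/AcOH 1:1, −30 to 0 °C; aq. NaHCO3
Reagents that add atoms: none
Why: Hydroxyl-directed reduction (Evans–Saksena type): acetate is exchanged for the C4 alkoxide and the tethered hydride is delivered through a chair-like six-membered transition state to the β face of C6, the face on which O4 lies, giving the 6α-alcohol (anti-1,3-diol); the reagent itself is too weak to reduce the ketone from outside.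

**Step 13**
Reactants: 20 dauc-8-ene-4β,6α-diol
Product: 21 6α-(tert-butyldimethylsilyloxy)dauc-8-en-4β-ol
Conditions: TBSOTf (1.1 equiv), 2,6-lutidine, CH2Cl2, −78 °C
Reagents that add atoms: tert-butyldimethylsilyl trifluoromethanesulfonate, CC(C)(C)[Si](C)(C)OS(=O)(=O)C(F)(F)F
Why: Silylation of the secondary C6 hydroxyl is far faster at −78 °C than that of the tertiary C4 hydroxyl, which is flanked by the isopropyl group; this masks the oxygen that would otherwise be acylated first.

**Step 14**
Reactants: 22 4-(benzyloxy)-3-methoxybenzoic acid
Product: 23 4-(benzyloxy)-3-methoxybenzoyl chloride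
Conditions: (COCl)2, DMF (cat.), CH2Cl2, 0 °C to rt
Reagents that add atoms: oxalyl chloride, O=C(Cl)C(=O)Cl
Why: Acid chloride formation through the chloroiminium species generated from DMF; the aryl benzyl ether is stable to these conditions.

**Step 15**
Reactants: 21 6α-(tert-butyldimethylsilyloxy)dauc-8-en-4β-ol; 23 4-(benzyloxy)-3-methoxybenzoyl chloride
Product: 24 6α-(tert-butyldimethylsilyloxy)dauc-8-en-4β-yl 4-(benzyloxy)-3-methoxybenzoate
Conditions: n-BuLi (1.05 equiv), THF, −78 °C; then 23 (1.5 equiv), −78 to 0 °C
Reagents that add atoms: none
Why: O-Acylation of a lithium tert-alkoxide by an aroyl chloride, the established way to tert-alkyl benzoates (the acid chloride has no α-hydrogen, so no ketene pathway competes); O6 is blocked and the low temperature is meant to outrun silyl migration.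

**Step 16**
Reactants: 24 6α-(tert-butyldimethylsilyloxy)dauc-8-en-4β-yl 4-(benzyloxy)-3-methoxybenzoate
Product: 25 6α-hydroxydauc-8-en-4β-yl 4-(benzyloxy)-3-methoxybenzoate
Conditions: HF·pyridine, pyridine, THF, 0 °C to rt
Reagents that add atoms: none
Why: Buffered fluoride cleaves the secondary silyl ether without generating a free alkoxide, so acyl transfer from O4 to O6 is not triggered; the tertiary ester, the benzyl ether and the alkene are inert.

**Step 17**
Reactants: 25 6α-hydroxydauc-8-en-4β-yl 4-(benzyloxy)-3-methoxybenzoate
Product: 26 8α,9α-epoxy-6α-hydroxydaucan-4β-yl 4-(benzyloxy)-3-methoxybenzoate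
Conditions: VO(acac)2 (5 mol%), t-BuOOH (1.5 equiv, decane), CH2Cl2, 0 °C to rt
Reagents that add atoms: tert-butyl hydroperoxide, CC(C)(C)OO
Why: Vanadium-catalysed hydroxyl-directed epoxidation of a cyclic homoallylic alcohol: the C6 vanadate ester delivers the peroxide oxygen to the α face of C8=C9, which is also the face left open by the β angular methyl, so C8 and C9 are set together; the cis epoxy alcohol cannot open the epoxide intramolecularly because backside approach is impossible.

**Step 18**
Reactants: 26 8α,9α-epoxy-6α-hydroxydaucan-4β-yl 4-(benzyloxy)-3-methoxybenzoate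
Product: 27 8α,9α-epoxy-6α-hydroxydaucan-4β-yl 4-hydroxy-3-methoxybenzoate (target)
Conditions: H2 (1 atm), Pd/C (10%), EtOAc, rt
Reagents that add atoms: none
Why: Hydrogenolysis of the aryl benzyl ether on palladium under neutral conditions; the non-benzylic trisubstituted epoxide and the tertiary ester should survive, and the absence of base keeps the acyl group on O4.

## Compound list

1 | 3-ethoxycyclohex-2-en-1-one | CCOC1=CC(=O)CCC1 | starting material
2 | allylmagnesium bromide | C=CC[Mg]Br | starting material
3 | 1-allyl-3-ethoxycyclohex-2-en-1-ol (racemic; formed as its magnesium alkoxide) | C=CCC1(O)C=C(OCC)CCC1 | intermediate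
4 | 3-allylcyclohex-2-en-1-one | C=CCC1=CC(=O)CCC1 | intermediate
5 | trimethylaluminium | C[Al](C)C | starting material
6 | (R)-3-allyl-3-methylcyclohexan-1-one | O=C1C[C@@](C)(CC=C)CCC1 | intermediate
7 | (5R)-5-allyl-2-hydroxy-5-methylcyclohexan-1-one (both C2 epimers) | O=C1C[C@@](C)(CC=C)CCC1O | intermediate
8 | methyl (3R)-3-allyl-3-methyl-6-oxohexanoate | COC(=O)C[C@@](C)(CC=C)CCC=O | intermediate
9 | isopropylmagnesium chloride | CC(C)[Mg]Cl | starting material
10 | methyl (3R)-3-allyl-6-hydroxy-3,7-dimethyloctanoate (both C6 epimers) | COC(=O)C[C@@](C)(CC=C)CCC(O)C(C)C | intermediate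
11 | methyl (3R)-3-allyl-3,7-dimethyl-6-oxooctanoate | COC(=O)C[C@@](C)(CC=C)CCC(=O)C(C)C | intermediate
12 | (3R)-3-allyl-3,7-dimethyl-6-oxooctanoic acid | OC(=O)C[C@@](C)(CC=C)CCC(=O)C(C)C | intermediate
13 | (3R)-3-allyl-3,7-dimethyl-6-oxooctanoic 4-methylbenzenesulfonic anhydride | Cc1ccc(cc1)S(=O)(=O)OC(=O)C[C@@](C)(CC=C)CCC(=O)C(C)C | intermediate
14 | (1R,2R,5R)-2-allyl-5-isopropyl-2-methyl-6-oxabicyclo[3.2.0]heptan-7-one (ring A β-lactone, lactone bridge cis to the C1 methyl) | O=C1O[C@@]2(C(C)C)CC[C@](C)(CC=C)[C@@H]12 | intermediate
15 | (1R,2R,5R)-5-allyl-2-hydroxy-2-isopropyl-N-methoxy-N,5-dimethylcyclopentane-1-carboxamide | CON(C)C(=O)[C@H]1[C@](O)(C(C)C)CC[C@]1(C)CC=C | intermediate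
16 | 2-methylallylmagnesium chloride | CC(=C)C[Mg]Cl | starting material
17 | 1-[(1R,2R,5R)-5-allyl-2-hydroxy-2-isopropyl-5-methylcyclopentyl]-1-[methoxy(methyl)amino]-3-methylbut-3-en-1-ol (present as its magnesium chelate) | CC(=C)CC(O)(N(C)OC)[C@H]1[C@](O)(C(C)C)CC[C@]1(C)CC=C | intermediate
18 | 1-[(1R,2R,5R)-5-allyl-2-hydroxy-2-isopropyl-5-methylcyclopentyl]-3-methylbut-3-en-1-one | CC(=C)CC(=O)[C@H]1[C@](O)(C(C)C)CC[C@]1(C)CC=C | intermediate
19 | 4β-hydroxydauc-8-en-6-one, (3R,3aR,8aR)-3-hydroxy-3-isopropyl-6,8a-dimethyl-1,2,3,3a,8,8a-hexahydroazulen-4(5H)-one | O[C@@]1(C(C)C)CC[C@]2(C)CC=C(C)CC(=O)[C@H]21 | intermediate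
20 | dauc-8-ene-4β,6α-diol (jaeschkeanadiol), (3R,3aS,4S,8aR)-3-isopropyl-6,8a-dimethyl-1,2,3,3a,4,5,8,8a-octahydroazulene-3,4-diol | O[C@@]1(C(C)C)CC[C@]2(C)CC=C(C)C[C@H](O)[C@H]21 | intermediate
21 | 6α-(tert-butyldimethylsilyloxy)dauc-8-en-4β-ol | O[C@@]1(C(C)C)CC[C@]2(C)CC=C(C)C[C@H](O[Si](C)(C)C(C)(C)C)[C@H]21 | intermediate
22 | 4-(benzyloxy)-3-methoxybenzoic acid | COc1cc(C(=O)O)ccc1OCc1ccccc1 | starting material
23 | 4-(benzyloxy)-3-methoxybenzoyl chloride | COc1cc(C(Cl)=O)ccc1OCc1ccccc1 | intermediate
24 | 6α-(tert-butyldimethylsilyloxy)dauc-8-en-4β-yl 4-(benzyloxy)-3-methoxybenzoate | COc1cc(C(=O)O[C@@]2(C(C)C)CC[C@]3(C)CC=C(C)C[C@H](O[Si](C)(C)C(C)(C)C)[C@H]32)ccc1OCc1ccccc1 | intermediate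
25 | 6α-hydroxydauc-8-en-4β-yl 4-(benzyloxy)-3-methoxybenzoate | COc1cc(C(=O)O[C@@]2(C(C)C)CC[C@]3(C)CC=C(C)C[C@H](O)[C@H]32)ccc1OCc1ccccc1 | intermediate
26 | 8α,9α-epoxy-6α-hydroxydaucan-4β-yl 4-(benzyloxy)-3-methoxybenzoate | COc1cc(C(=O)O[C@@]2(C(C)C)CC[C@]3(C)C[C@@H]4O[C@]4(C)C[C@H](O)[C@H]32)ccc1OCc1ccccc1 | intermediate
27 | 8α,9α-epoxy-6α-hydroxydaucan-4β-yl 4-hydroxy-3-methoxybenzoate, (1R,4R,5S,6S,8R,9S) in daucane numbering (CNP0315707.1) | COc1cc(C(=O)O[C@@]2(C(C)C)CC[C@]3(C)C[C@@H]4O[C@]4(C)C[C@H](O)[C@H]32)ccc1O | target

## Step count and least certain steps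

Total: 18 steps. Longest linear sequence: 17 steps (steps 1–13 and 15–18, from 1); step 14 is a one-step side branch.

**Step 8 (key step).** The ammonium enolate may add too slowly to the hindered isopropyl ketone, so that the activated acid is lost to oligomeric anhydrides or ketene-derived products. Facial control relative to C1 may also be incomplete and give a diastereomer mixture. Fallback: an auxiliary-controlled intramolecular aldol reaction that sets out from 12. The acid is converted through its pivalic mixed anhydride with lithiated 4-benzyloxazolidin-2-one (whichever enantiomer leads to the 1R,2R,5R aldol) into 4-benzyl-3-[(3R)-3-allyl-3,7-dimethyl-6-oxooctanoyl]oxazolidin-2-one F1. Soft enolisation with TiCl4 and iPr2NEt in CH2Cl2 (−78 to 0 °C) gives the chelated (Z)-enolate, which adds to the C4 ketone through a closed transition state (O4 and C6 necessarily cis, C5 face chosen by the auxiliary) to give the aldol adduct 4-benzyl-3-{[(1R,2R,5R)-5-allyl-2-hydroxy-2-isopropyl-5-methylcyclopentyl]carbonyl}oxazolidin-2-one F2. Transamidation with MeNH(OMe)·HCl/Me3Al releases the auxiliary and comes back to the route at 15.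

**Step 15.** The very hindered alkoxide may be acylated incompletely, or the silyl group may migrate from O6 to O4 so that the acyl group ends up on O6. Fallback: a non-migrating ether on O6, setting out from 20. Alkylation with NaH and 4-methoxybenzyl chloride (THF/DMF, 0 °C) takes the secondary alkoxide and gives 6α-(4-methoxybenzyloxy)dauc-8-en-4β-ol F3. The tertiary alcohol can then be acylated under forcing conditions (KN(SiMe3)2, 23, THF, 0 °C to rt) to 6α-(4-methoxybenzyloxy)dauc-8-en-4β-yl 4-(benzyloxy)-3-methoxybenzoate F4. Oxidative removal of the 4-methoxybenzyl group with DDQ in CH2Cl2/pH 7 buffer comes back to the route at 25.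

**Step 12.** Acetate/alkoxide exchange at the crowded tertiary C4 hydroxyl may be too slow, so that no internal hydride delivery takes place; forcing the reaction would open an undirected pathway with poor facial selectivity at C6. Fallback: reagent-controlled reduction before ring closure, setting out from 18. Corey–Bakshi–Shibata reduction with (R)-2-methyl-CBS-oxazaborolidine and catecholborane (toluene, −78 °C) distinguishes the branched C5 side from the CH2 side of the ketone and gives (1R,2S,3R)-3-allyl-2-[(1S)-1-hydroxy-3-methylbut-3-en-1-yl]-3-methyl-1-isopropylcyclopentan-1-ol F5. Ring-closing metathesis with the second-generation Grubbs catalyst under the conditions of step 11 then comes back to the route at 20.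

**Step 10.** A second addition of the very reactive allylic Grignard reagent may occur, or base-induced migration of the β,γ-double bond into conjugation and retro-aldol opening of the magnesium aldolate during warming or quench. Fallback: carbon–carbon bond formation at the aldehyde level under neutral conditions, setting out from 14. Reduction with LiAlH4 gives (1R,2S,3R)-3-allyl-2-(hydroxymethyl)-3-methyl-1-isopropylcyclopentan-1-ol F6. Selective oxidation of the primary alcohol (TEMPO, PhI(OAc)2, CH2Cl2) gives (1R,2R,5R)-5-allyl-2-hydroxy-2-isopropyl-5-methylcyclopentane-1-carbaldehyde F7. Allylboration with 2-methylallylboronic acid pinacol ester gives (1R,2S,3R)-3-allyl-2-(1-hydroxy-3-methylbut-3-en-1-yl)-3-methyl-1-isopropylcyclopentan-1-ol F8 as a mixture of carbinol epimers. Dess–Martin oxidation of the secondary alcohol comes back to the route at 18.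

**Step 2.** The doubly allylic CH2 of 4 may be deprotonated and the terminal double bond moved into conjugation before or during the conjugate addition, or the enantioselectivity may be lowered by the coordinating allyl group. Fallback: carry the allyl group as a protected acetaldehyde, setting out from 1. Addition of (1,3-dioxolan-2-ylmethyl)magnesium bromide and brief cold acid treatment gives 3-(1,3-dioxolan-2-ylmethyl)cyclohex-2-en-1-one F9. The same copper-catalysed Me3Al addition gives (R)-3-(1,3-dioxolan-2-ylmethyl)-3-methylcyclohexan-1-one F10. Acetal hydrolysis (aq. HCl, THF) gives 2-[(1R)-1-methyl-3-oxocyclohexyl]acetaldehyde F11. Wittig methylenation with one equivalent of Ph3P=CH2 at −78 to 0 °C reacts at the aldehyde first and comes back to the route at 6.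

## Further compounds

F1 | step 8 | 4-benzyl-3-[(3R)-3-allyl-3,7-dimethyl-6-oxooctanoyl]oxazolidin-2-one (configuration of the auxiliary not encoded in the SMILES of F1 and F2) | O=C1OCC(Cc2ccccc2)N1C(=O)C[C@@](C)(CC=C)CCC(=O)C(C)C
F2 | step 8 | 4-benzyl-3-{[(1R,2R,5R)-5-allyl-2-hydroxy-2-isopropyl-5-methylcyclopentyl]carbonyl}oxazolidin-2-one | O=C1OCC(Cc2ccccc2)N1C(=O)[C@H]3[C@](O)(C(C)C)CC[C@]3(C)CC=C
F3 | step 15 | 6α-(4-methoxybenzyloxy)dauc-8-en-4β-ol | O[C@@]1(C(C)C)CC[C@]2(C)CC=C(C)C[C@H](OCc3ccc(OC)cc3)[C@H]21
F4 | step 15 | 6α-(4-methoxybenzyloxy)dauc-8-en-4β-yl 4-(benzyloxy)-3-methoxybenzoate | COc1cc(C(=O)O[C@@]2(C(C)C)CC[C@]3(C)CC=C(C)C[C@H](OCc4ccc(OC)cc4)[C@H]32)ccc1OCc1ccccc1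
F5 | step 12 | (1R,2S,3R)-3-allyl-2-[(1S)-1-hydroxy-3-methylbut-3-en-1-yl]-3-methyl-1-isopropylcyclopentan-1-ol | CC(=C)C[C@H](O)[C@H]1[C@](O)(C(C)C)CC[C@]1(C)CC=C
F6 | step 10 | (1R,2S,3R)-3-allyl-2-(hydroxymethyl)-3-methyl-1-isopropylcyclopentan-1-ol | OC[C@H]1[C@](O)(C(C)C)CC[C@]1(C)CC=C
F7 | step 10 | (1R,2R,5R)-5-allyl-2-hydroxy-2-isopropyl-5-methylcyclopentane-1-carbaldehyde | O=C[C@H]1[C@](O)(C(C)C)CC[C@]1(C)CC=C
F8 | step 10 | (1R,2S,3R)-3-allyl-2-(1-hydroxy-3-methylbut-3-en-1-yl)-3-methyl-1-isopropylcyclopentan-1-ol (both carbinol epimers) | CC(=C)CC(O)[C@H]1[C@](O)(C(C)C)CC[C@]1(C)CC=C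
F9 | step 2 | 3-(1,3-dioxolan-2-ylmethyl)cyclohex-2-en-1-one | O=C1C=C(CC2OCCO2)CCC1
F10 | step 2 | (R)-3-(1,3-dioxolan-2-ylmethyl)-3-methylcyclohexan-1-one | O=C1C[C@@](C)(CC2OCCO2)CCC1
F11 | step 2 | 2-[(1R)-1-methyl-3-oxocyclohexyl]acetaldehyde | O=C1C[C@@](C)(CC=O)CCC1
A1 | alternative 1 | cis-6-isopropyl-3a-methyl-6-(triethylsilyloxy)hexahydropentalen-1(2H)-one (cis-fused bicyclo[3.3.0]octanone, silyloxy group cis to the angular methyl) | CC[Si](CC)(CC)O[C@@]1(C(C)C)CC[C@]2(C)CCC(=O)[C@H]12
A2 | alternative 1 | methyl 3-isopropyl-6,8a-dimethyl-4-(pyrrolidin-1-yl)-3-(triethylsilyloxy)-1,2,3,3a,8,8a-hexahydroazulene-5-carboxylate (cis ring fusion) | CC[Si](CC)(CC)O[C@@]1(C(C)C)CC[C@]2(C)CC=C(C)C(C(=O)OC)=C(N3CCCC3)[C@H]12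
A3 | alternative 2 | 2-allyl-2-methyl-1-[trans-3-(2-methylallyl)oxiran-2-yl]cyclobutan-1-ol (carbinol configuration open) | OC1(CC[C@]1(C)CC=C)[C@@H]1O[C@H]1CC(C)=C
A4 | alternative 2 | 3-allyl-2-(1-hydroxy-3-methylbut-3-enyl)-3-methylcyclopentanone | O=C1CC[C@](C)(CC=C)[C@H]1[C@@H](O)CC(=C)C
A5 | alternative 3 | (S)-terpinen-4-ol, (S)-4-methyl-1-(propan-2-yl)cyclohex-3-en-1-ol | CC1=CC[C@](O)(C(C)C)CC1
A6 | alternative 3 | dauc-8-ene-4β,6α-diol (jaeschkeanadiol; identical with 20) | O[C@@]1(C(C)C)CC[C@]2(C)CC=C(C)C[C@H](O)[C@H]21
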